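**Assumption:** the target SMILES has no stereodescriptors and the molecule has no stereocentre (the CMe2 carbons are not stereogenic), so no stereocontrol is needed; the enol forms drawn are one tautomer of each ring.

## Retrosynthetic overview

1. The target is the symmetric pentamer ring A–CH2–ring B–CH2–ring C–CH2–ring D–CH2–ring E (A, E = butyrylfilicinic acid; B, C, D = butyrylphloroglucinol).
2. Cut both CH2–ring C bonds: ring C is butyrylphloroglucinol 3 (double C-nucleophile) plus two copies of the electrophilic dimer 7 (ring A–CH2–ring B–CH2–NMe2).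
3. 7 comes from butyrylfilicinic acid 4 and bis-Mannich base 5 by exchanging one NMe2 for carbon, so every bridging CH2 is traced back to a benzylic C–N bond.
4. Key step: twofold C–N bond-forming aminomethylation of 3 (3 + 2 CH2O + 2 Me2NH gives 5), which stores both bridges of an inner ring as CH2–NMe2 groups.
5. No ring is constructed: the aromatic rings are phloroglucinol (acylated to 3), rings A and E arise by dearomatising gem-dimethylation (4); assembly order is ring B (as 5), then ring A (7), then two of 7 onto ring C.

## Route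

**Step 1**
Reactants: 1 phloroglucinol; 2 butanoyl chloride
Product: 3 butyrylphloroglucinol [1-(2,4,6-trihydroxyphenyl)butan-1-one]
Conditions: AlCl3 (4 equiv), PhNO2–CH2Cl2, 0 → 45 °C; ice/aq. HCl
Reagents that add atoms: none
Why: Friedel–Crafts C-acylation of the very electron-rich ring; the chelated ketone deactivates the ring, so 1.0 equiv of 2 gives the mono-ketone; no stereocentre is formed.

**Step 2**
Reactants: 3 butyrylphloroglucinol
Product: 4 butyrylfilicinic acid [2-butanoyl-3,5-dihydroxy-4,4-dimethylcyclohexa-2,5-dien-1-one]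
Conditions: NaOMe (3.2 equiv), MeI (2.4 equiv), MeOH, 0 °C → rt; aq. HCl
Reagents that add atoms: iodomethane (CI)
Why: Dearomatising C-alkylation of the phloroglucinol anion: the second methyl enters the same, now more electron-rich carbon, and the resulting delocalised triketone enolate resists further alkylation (modest yield, by-products removed by crystallisation); the quaternary carbon is not stereogenic.

**Step 3**
Reactants: 3 butyrylphloroglucinol
Product: 5 bis-Mannich base [1-{3,5-bis[(dimethylamino)methyl]-2,4,6-trihydroxyphenyl}butan-1-one]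
Conditions: 37% aq. CH2O (2.2 equiv) and 40% aq. Me2NH (2.4 equiv) premixed, EtOH, 0 °C → rt; filter
Reagents that add atoms: formaldehyde (C=O); dimethylamine (CNC)
Why: Phenolic Mannich reaction: amine and formaldehyde form the C–N bond (iminium) that is captured at each of the only two free ring carbons, so the reaction stops at the bis-adduct, which precipitates as a zwitterion; no stereocentre is formed.

**Step 4**
Reactants: 4 butyrylfilicinic acid; 5 bis-Mannich base
Product: 7 ring A–CH2–ring B–CH2NMe2 Mannich dimer (zwitterion), via ring-B ortho-quinone methide 6 (not isolated)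
Conditions: 5 (1.05 equiv), MeCN (0.05 M), 45 °C, N2 sparge (Me2NH swept out), no added base; filter
Reagents that add atoms: none
Why: Proposed new method: proton-inventory-gated single deaminative C-alkylation of a bis-Mannich base — acid 4 (pKa about 3–4) protonates one NMe2 of 5 and 5's own phenol the other, so ring B is a phenoxide that expels Me2NH (E1cB) to give 6, which the enolate of 4 traps at its one free carbon (Michael addition); each event removes one base (Me2NH leaves with the gas stream) and the new triketone enol in 7 parks its proton on the surviving NMe2, so ring B of 7 carries no phenoxide once 4 is consumed and the second arm stays latent while 7 crystallises; closest known reaction type is the thermal retro-Mannich/Michael alkylation of carbon acids by phenolic Mannich bases, not yet run as a self-terminating mono-exchange on a bis-Mannich base; no stereocentre is formed.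

**Step 5**
Reactants: 7 Mannich dimer (2.1 equiv); 3 butyrylphloroglucinol (1.0 equiv)
Product: 10 target pentamer CNP0188003.0, via dimer ortho-quinone methide 8 (not isolated), via ring A–ring B–ring C trimer 9 (not isolated)
Conditions: Et3N (0.2 equiv), 1,4-dioxane, 60 °C, closed vessel; then 1 M HCl
Reagents that add atoms: none
Why: Known deaminative ortho-quinone-methide Friedel–Crafts alkylation (retro-Mannich/Michael): in a closed vessel the liberated Me2NH stays as the base that regenerates the ring-B phenoxide of 7, 8 forms continuously and alkylates the two free carbons of 3 in turn; neither 7 nor 10 has a free nucleophilic ring carbon, so nothing can oligomerise; no stereocentre is formed.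

## Compound list

1 | phloroglucinol (benzene-1,3,5-triol) | Oc1cc(O)cc(O)c1 | starting material
2 | butanoyl chloride | CCCC(Cl)=O | starting material
3 | butyrylphloroglucinol, 1-(2,4,6-trihydroxyphenyl)butan-1-one | CCCC(=O)c1c(O)cc(O)cc1O | intermediate
4 | butyrylfilicinic acid, 2-butanoyl-3,5-dihydroxy-4,4-dimethylcyclohexa-2,5-dien-1-one | CCCC(=O)C1=C(O)C(C)(C)C(O)=CC1=O | intermediate
5 | bis-Mannich base, 1-{3,5-bis[(dimethylamino)methyl]-2,4,6-trihydroxyphenyl}butan-1-one | CCCC(=O)c1c(O)c(CN(C)C)c(O)c(CN(C)C)c1O | intermediate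
6 | ring-B ortho-quinone methide (not isolated), 2-butanoyl-4-[(dimethylamino)methyl]-3,5-dihydroxy-6-methylidenecyclohexa-2,4-dien-1-one | CCCC(=O)C1=C(O)C(CN(C)C)=C(O)C(=C)C1=O | intermediate
7 | Mannich dimer, 2-butanoyl-6-({3-butanoyl-5-[(dimethylamino)methyl]-2,4,6-trihydroxyphenyl}methyl)-3,5-dihydroxy-4,4-dimethylcyclohexa-2,5-dien-1-one | CCCC(=O)C1=C(O)C(C)(C)C(O)=C(Cc2c(O)c(CN(C)C)c(O)c(C(=O)CCC)c2O)C1=O | intermediate
8 | dimer ortho-quinone methide (not isolated): 7 with exocyclic CH2= in place of CH2NMe2 and C=O at the neighbouring former phenol carbon | CCCC(=O)C1=C(O)C(C)(C)C(O)=C(CC2=C(O)C(=C)C(=O)C(C(=O)CCC)=C2O)C1=O | intermediate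
9 | ring A–CH2–ring B–CH2–ring C trimer (not isolated), one free CH left on ring C | CCCC(=O)C1=C(O)C(C)(C)C(O)=C(Cc2c(O)c(Cc3c(O)cc(O)c(C(=O)CCC)c3O)c(O)c(C(=O)CCC)c2O)C1=O | intermediate
10 | CNP0188003.0, pentamer ring A–CH2–ring B–CH2–ring C–CH2–ring D–CH2–ring E | CCCC(=O)C1=C(O)C(C)(C)C(O)=C(Cc2c(O)c(Cc3c(O)c(Cc4c(O)c(CC5=C(O)C(C)(C)C(O)=C(C(=O)CCC)C5=O)c(O)c(C(=O)CCC)c4O)c(O)c(C(=O)CCC)c3O)c(O)c(C(=O)CCC)c2O)C1=O | target

## Summary

Total step count: 5. Longest linear sequence: 4 steps (1 → 3 → 4 → 7 → 10, or 1 → 3 → 5 → 7 → 10).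

**Three steps most likely to fail**

Step 4 (proposed new step; the risk is a second exchange giving ring A–CH2–ring B–CH2–ring A, or stalling). The fallback uses known chemistry, sets out from 4 and comes back at 7. 4 is treated with bis(dimethylamino)methane in MeCN at 0 °C to give its Mannich base, 2-butanoyl-6-[(dimethylamino)methyl]-3,5-dihydroxy-4,4-dimethylcyclohexa-2,5-dien-1-one F1. Without isolation this is heated with 3 (4 equiv, excess recovered) in dioxane at 60 °C to give norflavaspidic acid BB (ring A–CH2–ring B) F2. Ordinary Mannich aminomethylation of the single free ring carbon of F2 (aq. CH2O, Me2NH, EtOH, 0 °C → rt) then gives 7.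

Step 5 (risk: base-induced scrambling of methylene bridges, or incomplete second alkylation of ring C). The fallback reverses the order of assembly, sets out from 5 and comes back at 10. 5 is heated with 3 (8 equiv, excess recovered) in dioxane to give the ring B–CH2–ring C–CH2–ring D trimer, 1-(3,5-bis{[3-butanoyl-2,4,6-trihydroxyphenyl]methyl}-2,4,6-trihydroxyphenyl)butan-1-one F3. Its two terminal free carbons are then capped with 4 (2.2 equiv) and aq. CH2O in 1% aq. KOH at 0 °C → rt (classical alkaline formaldehyde condensation). The capping runs through the methylidene triketone formed in the flask from 4 and CH2O, 2-butanoyl-3-hydroxy-4,4-dimethyl-6-methylidenecyclohex-2-ene-1,5-dione F4, and gives 10.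

Step 2 (risk: mixtures of mono-, gem-di- and tri-C-methylated products, low yield). The fallback blocks the second free carbon, sets out from 3 and comes back at 4. A second Friedel–Crafts butanoylation of 3 with 2 (AlCl3, PhNO2, 60 °C) gives 2,4-dibutanoylphloroglucinol, 1,1'-(2,4,6-trihydroxy-1,3-phenylene)di(butan-1-one) F5. Its only free ring carbon takes both methyl groups (MeI, NaOMe, MeOH) without regiochemical choice to give 2,6-dibutanoyl-3,5-dihydroxy-4,4-dimethylcyclohexa-2,5-dien-1-one F6. Acidic retro-Claisen removal of one butanoyl group (80% H2SO4, 80 °C, stopped at mono-deacylation) returns 4.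

## Further compounds

F1 | step 4 | 2-butanoyl-6-[(dimethylamino)methyl]-3,5-dihydroxy-4,4-dimethylcyclohexa-2,5-dien-1-one | CCCC(=O)C1=C(O)C(C)(C)C(O)=C(CN(C)C)C1=O
F2 | step 4 | norflavaspidic acid BB, 2-butanoyl-6-[(3-butanoyl-2,4,6-trihydroxyphenyl)methyl]-3,5-dihydroxy-4,4-dimethylcyclohexa-2,5-dien-1-one | CCCC(=O)C1=C(O)C(C)(C)C(O)=C(Cc2c(O)cc(O)c(C(=O)CCC)c2O)C1=O
F3 | step 5 | ring B–CH2–ring C–CH2–ring D trimer, 1-(3,5-bis{[3-butanoyl-2,4,6-trihydroxyphenyl]methyl}-2,4,6-trihydroxyphenyl)butan-1-one | CCCC(=O)c1c(O)cc(O)c(Cc2c(O)c(Cc3c(O)cc(O)c(C(=O)CCC)c3O)c(O)c(C(=O)CCC)c2O)c1O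
F4 | step 5 | 2-butanoyl-3-hydroxy-4,4-dimethyl-6-methylidenecyclohex-2-ene-1,5-dione | CCCC(=O)C1=C(O)C(C)(C)C(=O)C(=C)C1=O
F5 | step 2 | 1,1'-(2,4,6-trihydroxy-1,3-phenylene)di(butan-1-one) | CCCC(=O)c1c(O)cc(O)c(C(=O)CCC)c1O
F6 | step 2 | 2,6-dibutanoyl-3,5-dihydroxy-4,4-dimethylcyclohexa-2,5-dien-1-one | CCCC(=O)C1=C(O)C(C)(C)C(O)=C(C(=O)CCC)C1=O
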